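**Strategy.** The plan ties stereocentre C* temporarily to the oxygen that becomes the ring B methoxy group (ring A: anisyl; ring B: resorcinol-derived; ring C: stilbene aryl). That oxygen is ortho to the ring B carbon bearing the CH2CH2 chain, so O, two ring B carbons, both chain carbons and C* outline the pyran of a 2H-chromene carrying rings A and C on C2. One acid-catalysed propargyl Claisen/oxa-6π cascade joins propargylic alcohol 6 (rings A and C, OH and ethynyl on one carbon, Br as stilbene handle) to monosilylated resorcinol 8, forming the ring B–chain C–C bond and the O–C* bond. Reductive opening, O-methylation, asymmetric hydrogenation, Heck coupling and desilylation follow.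

Key step: step 5

Assumption: the facial sense of the iridium-catalysed hydrogenation of 14 cannot be assigned on paper, so the ligand used in step 8 is whichever antipode a pilot run shows to give the (S)-product.

Step 1
Reactants: 1 4-bromo-2,6-dimethoxybenzaldehyde; 2 4-methoxyphenylmagnesium bromide
Product: 3 (4-bromo-2,6-dimethoxyphenyl)(4-methoxyphenyl)methanol (racemic)
Conditions: THF, 0 °C to 20 °C; then sat. aq. NH4Cl
Reagents that add atoms: none
Why: Grignard 1,2-addition to a non-enolisable aryl aldehyde is fast at 0 °C, where the aryl bromide does not exchange; the carbinol centre is racemic and is erased in step 2.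

Step 2
Reactants: 3 (4-bromo-2,6-dimethoxyphenyl)(4-methoxyphenyl)methanol
Product: 4 (4-bromo-2,6-dimethoxyphenyl)(4-methoxyphenyl)methanone
Conditions: activated MnO2, CH2Cl2, 20 °C
Reagents that add atoms: none
Why: MnO2 oxidation of a diaryl carbinol runs under neutral heterogeneous conditions, which keeps the acid-labile, doubly donor-substituted benzhydrol from ionising.

Step 3
Reactants: 4 (4-bromo-2,6-dimethoxyphenyl)(4-methoxyphenyl)methanone; 5 ethynylmagnesium bromide
Product: 6 1-(4-bromo-2,6-dimethoxyphenyl)-1-(4-methoxyphenyl)prop-2-yn-1-ol (racemic)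
Conditions: THF, 0 °C to 45 °C; then sat. aq. NH4Cl
Reagents that add atoms: none
Why: Acetylide 1,2-addition to a non-enolisable diaryl ketone, in which the slim sp nucleophile passes the two ortho methoxy groups; the tertiary carbinol centre is racemic and needs no control because this carbon is set anew in step 8.

Step 4
Reactants: 7 resorcinol
Product: 8 3-(triisopropylsilyloxy)phenol
Conditions: i-Pr3SiCl (1 equiv), resorcinol (3 equiv), imidazole, DMF, 0 °C to 20 °C
Reagents that add atoms: chlorotriisopropylsilane, CC(C)[Si](Cl)(C(C)C)C(C)C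
Why: Imidazole-mediated O-silylation with the diol in excess favours the monoether, the surplus resorcinol is washed out with water, and the bulky silyl group both marks the oxygen that stays free and shields the ring carbon between the two oxygens in step 5.

Step 5
Reactants: 6 1-(4-bromo-2,6-dimethoxyphenyl)-1-(4-methoxyphenyl)prop-2-yn-1-ol; 8 3-(triisopropylsilyloxy)phenol
Product: 12 2-(4-bromo-2,6-dimethoxyphenyl)-2-(4-methoxyphenyl)-7-(triisopropylsilyloxy)-2H-chromene (racemic), via aryl propargyl ether 9 (not isolated), via ortho-allenylphenol 10 (not isolated), via ortho-quinone allide 11 (not isolated)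
Conditions: pyridinium p-toluenesulfonate (10 mol %), HC(OMe)3, ClCH2CH2Cl, 70 °C, subdued light; chromatography on Et3N-deactivated silica
Reagents that add atoms: none
Why: The pyridinium acid ionises the tertiary propargylic alcohol of 6 to a cation shared by both donor-substituted aryl rings, and the free hydroxyl of 8 captures it at the carbinol carbon to give ether 9. An acid-assisted [3,3] propargyl Claisen shift then links the alkyne terminus to the ring B carbon ortho to oxygen, which is the new C–C bond, and tautomerisation of the resulting dienone gives allenylphenol 10. A 1,5-hydrogen shift from oxygen to the central allene carbon gives ortho-quinone allide 11, whose thermal, disrotatory oxa-6π electrocyclisation joins the oxygen to the diaryl carbon and closes the six-membered pyran ring. The nearest precedent is the chromenylation of phenols and naphthols with 1,1-diarylpropargyl alcohols under acid catalysis, the standard entry to photochromic 2,2-diaryl-2H-chromenes. The one stereocentre formed, C2, is racemic and needs no control, because step 6 returns this carbon to sp2. What the step needs is regioselectivity, rearrangement to the ring B carbon para to the silyloxy group and not to the carbon between the two oxygens, which the bulk of the triisopropylsilyl group should secure, while the orthoformate takes up the water formed and so holds back Meyer–Schuster rearrangement of 6.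

Step 6
Reactants: 12 2-(4-bromo-2,6-dimethoxyphenyl)-2-(4-methoxyphenyl)-7-(triisopropylsilyloxy)-2H-chromene
Product: 13 2-[3-(4-bromo-2,6-dimethoxyphenyl)-3-(4-methoxyphenyl)prop-2-enyl]-5-(triisopropylsilyloxy)phenol (E/Z mixture)
Conditions: LiAlH4/AlCl3 (1:1, premixed to AlH2Cl, 1.5 equiv), Et2O, −20 °C to 0 °C; then H2O, aq. potassium sodium tartrate
Reagents that add atoms: none
Why: Mixed-hydride hydrogenolysis of an activated allylic, doubly benzylic aryl ether, as in the mixed-hydride reduction of 2′-hydroxychalcones to 2-cinnamylphenols: the Lewis-acidic chloroalane binds the pyran oxygen, the C2–O bond ionises to an aluminium phenoxide paired with a 1,1-diarylallyl cation, and hydride passes from aluminium through a six-membered array to the unhindered ring B benzylic terminus C4 and not to the crowded diaryl carbon, so the diaryl carbon stays sp2 as an E/Z alkene pair while aryl bromide, methyl ethers and the bulky aryl silyl ether are left alone at 0 °C.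

Step 7
Reactants: 13 2-[3-(4-bromo-2,6-dimethoxyphenyl)-3-(4-methoxyphenyl)prop-2-enyl]-5-(triisopropylsilyloxy)phenol
Product: 14 {4-[(2Z)-3-(4-bromo-2,6-dimethoxyphenyl)-3-(4-methoxyphenyl)prop-2-enyl]-3-methoxyphenoxy}triisopropylsilane
Conditions: MeI, K2CO3, acetone, 50 °C; then separation of the geometric isomers (AgNO3-impregnated silica or preparative HPLC)
Reagents that add atoms: iodomethane, CI
Why: Williamson methylation of the phenoxide fixes the former pyran oxygen as the ring B methoxy group under carbonate conditions too weak to move the alkene into conjugation or to cleave the aryl silyl ether, and the Z isomer (ring C cis to the CH2 group, expected to be the major one because the twisted 2,6-dimethoxyaryl ring tolerates the cis substituent better than the coplanar anisyl ring) is then isolated geometrically pure and is the only material carried on.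

Step 8
Reactants: 14 {4-[(2Z)-3-(4-bromo-2,6-dimethoxyphenyl)-3-(4-methoxyphenyl)prop-2-enyl]-3-methoxyphenoxy}triisopropylsilane
Product: 15 {4-[(3S)-3-(4-bromo-2,6-dimethoxyphenyl)-3-(4-methoxyphenyl)propyl]-3-methoxyphenoxy}triisopropylsilane
Conditions: [Ir(cod)(t-BuPHOX)]B[3,5-(CF3)2C6H3]4 (2 mol %; ligand enantiomer chosen for the S configuration of 15; t-BuPHOX = 4-tert-butyl-2-[2-(diphenylphosphanyl)phenyl]-4,5-dihydrooxazole), H2 (50 bar), CH2Cl2, 25 °C
Reagents that add atoms: none
Why: Iridium-catalysed asymmetric hydrogenation of an unfunctionalised trisubstituted 1,1-diarylalkene with a cationic phosphinooxazoline complex and a non-coordinating borate anion: the geometrically pure alkene presents a twisted di-ortho-substituted ring and a coplanar anisyl ring of very different shape, so the chiral ligand pocket should deliver H2 to one enantiotopic face and set C* as S under catalyst control, while the aryl bromide and the silyl ether are untouched.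

Step 9
Reactants: 15 {4-[(3S)-3-(4-bromo-2,6-dimethoxyphenyl)-3-(4-methoxyphenyl)propyl]-3-methoxyphenoxy}triisopropylsilane; 16 tert-butyl(4-ethenylphenoxy)dimethylsilane
Product: 17 tert-butyl{4-[(E)-2-{3,5-dimethoxy-4-[(1S)-3-[2-methoxy-4-(triisopropylsilyloxy)phenyl]-1-(4-methoxyphenyl)propyl]phenyl}ethenyl]phenoxy}dimethylsilane
Conditions: Pd2(dba)3 (2 mol %), [HP(t-Bu)3]BF4 (8 mol %), Cy2NMe, 1,4-dioxane, 70 °C
Reagents that add atoms: none
Why: Mizoroki–Heck coupling: zerovalent palladium inserts into the unhindered C–Br bond, syn carbopalladation of the styrene at its terminal carbon and syn β-hydride elimination give the E-stilbene, and the mild amine base leaves the non-acidic diarylmethine stereocentre and both silyl ethers alone.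

Step 10
Reactants: 17 tert-butyl{4-[(E)-2-{3,5-dimethoxy-4-[(1S)-3-[2-methoxy-4-(triisopropylsilyloxy)phenyl]-1-(4-methoxyphenyl)propyl]phenyl}ethenyl]phenoxy}dimethylsilane
Product: 18 4-[(E)-2-{4-[(1S)-3-(4-hydroxy-2-methoxyphenyl)-1-(4-methoxyphenyl)propyl]-3,5-dimethoxyphenyl}ethenyl]phenol (CNP0182684.1)
Conditions: Bu4NF, AcOH, THF, 0 °C to 20 °C
Reagents that add atoms: none
Why: Fluoride cleaves both aryl silyl ethers in one operation (strong Si–F bond), and the acetic acid buffer keeps the electron-rich hydroxystilbene from standing as an oxidisable phenoxide; the stereocentre and the E-alkene are not touched.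

**Compound list**

1 | 4-bromo-2,6-dimethoxybenzaldehyde | O=Cc1c(OC)cc(Br)cc1OC | starting material
2 | 4-methoxyphenylmagnesium bromide | COc1ccc([Mg]Br)cc1 | starting material
3 | (4-bromo-2,6-dimethoxyphenyl)(4-methoxyphenyl)methanol, racemic | COc1ccc(C(O)c2c(OC)cc(Br)cc2OC)cc1 | intermediate
4 | (4-bromo-2,6-dimethoxyphenyl)(4-methoxyphenyl)methanone | COc1ccc(C(=O)c2c(OC)cc(Br)cc2OC)cc1 | intermediate
5 | ethynylmagnesium bromide | C#C[Mg]Br | starting material
6 | 1-(4-bromo-2,6-dimethoxyphenyl)-1-(4-methoxyphenyl)prop-2-yn-1-ol, racemic | COc1ccc(C(O)(C#C)c2c(OC)cc(Br)cc2OC)cc1 | intermediate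
7 | resorcinol | Oc1cccc(O)c1 | starting material
8 | 3-(triisopropylsilyloxy)phenol | CC(C)[Si](C(C)C)(C(C)C)Oc1cccc(O)c1 | intermediate
9 | {3-[1-(4-bromo-2,6-dimethoxyphenyl)-1-(4-methoxyphenyl)prop-2-ynyloxy]phenoxy}triisopropylsilane, racemic, not isolated | COc1ccc(C(C#C)(Oc2cccc(O[Si](C(C)C)(C(C)C)C(C)C)c2)c2c(OC)cc(Br)cc2OC)cc1 | intermediate
10 | 2-[3-(4-bromo-2,6-dimethoxyphenyl)-3-(4-methoxyphenyl)propa-1,2-dienyl]-5-(triisopropylsilyloxy)phenol, racemic allene, not isolated | COc1ccc(C(=C=Cc2ccc(O[Si](C(C)C)(C(C)C)C(C)C)cc2O)c2c(OC)cc(Br)cc2OC)cc1 | intermediate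
11 | 6-[3-(4-bromo-2,6-dimethoxyphenyl)-3-(4-methoxyphenyl)prop-2-enylidene]-3-(triisopropylsilyloxy)cyclohexa-2,4-dien-1-one, not isolated | COc1ccc(C(=CC=C2C=CC(O[Si](C(C)C)(C(C)C)C(C)C)=CC2=O)c2c(OC)cc(Br)cc2OC)cc1 | intermediate
12 | 2-(4-bromo-2,6-dimethoxyphenyl)-2-(4-methoxyphenyl)-7-(triisopropylsilyloxy)-2H-chromene, racemic | COc1ccc(C2(c3c(OC)cc(Br)cc3OC)C=Cc3ccc(O[Si](C(C)C)(C(C)C)C(C)C)cc3O2)cc1 | intermediate
13 | 2-[3-(4-bromo-2,6-dimethoxyphenyl)-3-(4-methoxyphenyl)prop-2-enyl]-5-(triisopropylsilyloxy)phenol, E/Z mixture | COc1ccc(C(=CCc2ccc(O[Si](C(C)C)(C(C)C)C(C)C)cc2O)c2c(OC)cc(Br)cc2OC)cc1 | intermediate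
14 | {4-[(2Z)-3-(4-bromo-2,6-dimethoxyphenyl)-3-(4-methoxyphenyl)prop-2-enyl]-3-methoxyphenoxy}triisopropylsilane | COc1ccc(/C(=C/Cc2ccc(O[Si](C(C)C)(C(C)C)C(C)C)cc2OC)c2c(OC)cc(Br)cc2OC)cc1 | intermediate
15 | {4-[(3S)-3-(4-bromo-2,6-dimethoxyphenyl)-3-(4-methoxyphenyl)propyl]-3-methoxyphenoxy}triisopropylsilane | COc1ccc([C@H](CCc2ccc(O[Si](C(C)C)(C(C)C)C(C)C)cc2OC)c2c(OC)cc(Br)cc2OC)cc1 | intermediate
16 | tert-butyl(4-ethenylphenoxy)dimethylsilane | C=Cc1ccc(O[Si](C)(C)C(C)(C)C)cc1 | starting material
17 | tert-butyl{4-[(E)-2-{3,5-dimethoxy-4-[(1S)-3-[2-methoxy-4-(triisopropylsilyloxy)phenyl]-1-(4-methoxyphenyl)propyl]phenyl}ethenyl]phenoxy}dimethylsilane | COc1ccc([C@H](CCc2ccc(O[Si](C(C)C)(C(C)C)C(C)C)cc2OC)c2c(OC)cc(/C=C/c3ccc(O[Si](C)(C)C(C)(C)C)cc3)cc2OC)cc1 | intermediate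
18 | 4-[(E)-2-{4-[(1S)-3-(4-hydroxy-2-methoxyphenyl)-1-(4-methoxyphenyl)propyl]-3,5-dimethoxyphenyl}ethenyl]phenol | COc1ccc([C@H](CCc2ccc(O)cc2OC)c2c(OC)cc(/C=C/c3ccc(O)cc3)cc2OC)cc1 | target

**Step count.** Total: 10 steps. Longest linear sequence: 9 steps (steps 1–3 and 5–10, from 1 to 18); step 4 is the one-step side branch.

**Steps most likely to fail, with fallbacks**

Step 5 (key step). The propargylic cation may be captured by traces of water and drift into Meyer–Schuster rearrangement, or it may alkylate ring B at the carbon para to the hydroxyl, so that the Claisen/electrocyclisation sequence is starved. The fallback makes the rearrangement deliberate and sets out from 6. Catalytic p-TsOH in wet THF should convert 6 into 3-(4-bromo-2,6-dimethoxyphenyl)-3-(4-methoxyphenyl)prop-2-enal F1. Phenol 8 is heated with Ti(OEt)4 in toluene with removal of ethanol to give triethoxy[3-(triisopropylsilyloxy)phenoxy]titanium F2. Addition of F1 at reflux should then bring about the ortho-selective aldol-type attack of the titanium aryloxide on the enal, loss of the titanium-bound oxygen and oxa-6π closure. This known chromene synthesis forms the same two bonds and comes back to the route at 12.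

Step 6. Hydride may be delivered to the diaryl terminus of the ion pair, which would create the stereocentre without control and leave a styrene. The Lewis-acidic medium may also re-ionise the electron-rich product alkene, so that a second hydride transfer gives racemic saturated material that would later erode the enantiomeric purity. Loosening of the silyl ether is a lesser concern. The fallback sets out from 12 and gives up the prochiral alkene. Et3SiH and CF3CO2H in CH2Cl2 at 0 °C should ionise the doubly benzylic allylic C–O bond, reduce the cation, protonate the resulting alkene and reduce again (ionic hydrogenation). This should give racemic 2-[3-(4-bromo-2,6-dimethoxyphenyl)-3-(4-methoxyphenyl)propyl]-5-(triisopropylsilyloxy)phenol F3. Preparative HPLC on a polysaccharide chiral phase would then provide 2-[(3S)-3-(4-bromo-2,6-dimethoxyphenyl)-3-(4-methoxyphenyl)propyl]-5-(triisopropylsilyloxy)phenol F4. Methylation of F4 with MeI and K2CO3 in acetone comes back to the route at 15.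

Step 8. Turnover at the hindered alkene may be poor, or acid-promoted E/Z isomerisation or double-bond migration of the electron-rich diarylalkene may outrun hydrogen transfer and erode the enantiomeric purity; the step also depends on complete geometric purification in step 7. The fallback sets out from 14 and draws no stereochemical information from the alkene, so its geometric purity no longer matters. Hydrogenation with the achiral, more active complex [Ir(cod)(PCy3)(py)]PF6 under H2 in CH2Cl2 should give racemic {4-[3-(4-bromo-2,6-dimethoxyphenyl)-3-(4-methoxyphenyl)propyl]-3-methoxyphenoxy}triisopropylsilane F5. Its enantiomers are separated by preparative chiral HPLC or SFC, and the S enantiomer comes back to the route at 15.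

**Further compounds**

F1 | step 5 | 3-(4-bromo-2,6-dimethoxyphenyl)-3-(4-methoxyphenyl)prop-2-enal (E/Z mixture) | COc1ccc(C(=CC=O)c2c(OC)cc(Br)cc2OC)cc1
F2 | step 5 | triethoxy[3-(triisopropylsilyloxy)phenoxy]titanium | CCO[Ti](OCC)(OCC)Oc1cccc(O[Si](C(C)C)(C(C)C)C(C)C)c1
F3 | step 6 | 2-[3-(4-bromo-2,6-dimethoxyphenyl)-3-(4-methoxyphenyl)propyl]-5-(triisopropylsilyloxy)phenol, racemic | COc1ccc(C(CCc2ccc(O[Si](C(C)C)(C(C)C)C(C)C)cc2O)c2c(OC)cc(Br)cc2OC)cc1
F4 | step 6 | 2-[(3S)-3-(4-bromo-2,6-dimethoxyphenyl)-3-(4-methoxyphenyl)propyl]-5-(triisopropylsilyloxy)phenol | COc1ccc([C@H](CCc2ccc(O[Si](C(C)C)(C(C)C)C(C)C)cc2O)c2c(OC)cc(Br)cc2OC)cc1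
F5 | step 8 | {4-[3-(4-bromo-2,6-dimethoxyphenyl)-3-(4-methoxyphenyl)propyl]-3-methoxyphenoxy}triisopropylsilane, racemic | COc1ccc(C(CCc2ccc(O[Si](C(C)C)(C(C)C)C(C)C)cc2OC)c2c(OC)cc(Br)cc2OC)cc1
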